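The readings stem from a simulated flask with constants of no real substance; scatter was added.

Time is what the question turns on. Capture of the intermediate by the first nucleophile is a reversible candidate step and capture by the second is not, so target is the kinetic product and other capture product the thermodynamic one. The late ratio therefore shows how far the flask has travelled towards other capture product.

| setting | Friday's | Sunday's | flask |
|---|---|---|---|
| starting material | 0.010 M | 0.010 M | 0.010 M |
| first nucleophile | 1 equiv | 1.5 equiv | 2.00 equiv |
| solid second nucleophile | 5 equiv | 5 equiv | 5.00 equiv |
| remark | run made earlier | run made earlier |  |
| time |  |  | 6.0 h |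

| run | time / h | other capture product / % | target / % |
|---|---|---|---|
| Friday's | 0.500 | 13 | 8 |
| Friday's | 1.00 | 27 | 9 |
| Friday's | 2.00 | 48 | 9 |
| Friday's | 4.00 | 73 | 5 |
| Friday's | 8.00 | 95 | 2 |
| Sunday's | 1.33 | 31 | 15 |
| Sunday's | 3.00 | 61 | 11 |
| Sunday's | 4.00 | 74 | 7 |
| Sunday's | 6.00 | 85 | 5 |
| Sunday's | 8.00 | 93 | 2 |

(readings scatter by 1.5 percentage points)

- for target the idle adduct is counted in
- as a solid, counted per litre of solution: solid second nucleophile
- the earlier runs were read with a standard deviation of 1.5 percentage points
- candidate steps: starting material <-> intermediate; first nucleophile + intermediate <-> target; second nucleophile + intermediate -> other capture product; second nucleophile + target <-> idle adduct; solid second nucleophile <-> second nucleophile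
- at the start none of the solid second nucleophile is in solution

- ratio of other capture product to target at 2.0 min
- ratio of other capture product to target at 25 min
- ratio of other capture product to target at 6.0 h
- which of other capture product and target there is more of at 6.0 h

Late on, I take target to follow the remaining starting material and the first nucleophile in proportion, so the ratio is

(100 − remaining − target) / target, with target = holding ratio · c_first nucleophile · remaining.

Which inputs matter? I get the remaining starting material as a difference, so the scatter of 1.5 percentage points on either reading, 85% of other capture product or 5% of target, passes into it, and both readings must be good. The remaining starting material at 4.00 h is 22.0% on Friday and 19.0% on Sunday, so I borrow Sunday's 10.0% at 6.00 h. The solid second nucleophile is 5.00 equiv in each flask, so it stays inside the ratio.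

Pooling Sunday's readings at 3.00 h and 4.00 h, where target reads 11% and 7%, down from 15% at 1.33 h, I read

25.5 M⁻¹

as the holding ratio, late c_target over c_starting material times c_first nucleophile. Friday's reading at 4.00 h gives 22.7 M⁻¹. For the flask, target is then

5.11%, and the ratio 16.6.

The forecast gives 0.05, 0.5 and 12, with other capture product ahead, on the ground that “target tracks remaining starting material”. My late figure is higher than its figure.

    starting material ⇌ intermediate (K = 0.00350, k = 2.30 × 10⁻⁴ s⁻¹)
    first nucleophile + intermediate ⇌ target (K = 970 M⁻¹, k = 5.60 M⁻¹ s⁻¹)
    second nucleophile + intermediate → other capture product (k = 11.0 M⁻¹ s⁻¹)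
    second nucleophile + target ⇌ idle adduct, settled at all times (K = 1700 M⁻¹)
    solid second nucleophile ⇌ second nucleophile, rate k5*(cs5 - [second nucleophile]) while solid is left; crystals form when [second nucleophile] > cs5 (solubility = 5.70 mM, k = 0.00380 s⁻¹)

The flask gives 0.121 at 2.0 min, 0.687 at 25 min and 15.1 at 6.0 h, with other capture product ahead. At 6.00 h it holds 83.6% of other capture product, 5.52% of target and 10.9% of starting material, with 97% of the first nucleophile unbound. The holding ratio applied to those amounts gives 5.40% of target. The neighbouring flask with 0.800 equiv of first nucleophile keeps 10.0% of starting material and 98% of its first nucleophile, so the holding ratio gives 2.00% of target there, and that flask holds 1.92%.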